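## Structural features

Suaveolindole is a cyclohexane substituted on four ring carbons: C1 is a CH with a 2-carboxyethyl chain, C2 is quaternary with a methyl group and a methylene linked to C3 of an otherwise unsubstituted indole, C3 is a CH with a methyl group, and C6 bears an exocyclic isopropylidene group, while C4 and C5 are methylenes. The stereocentres C1, C2 and C3 are contiguous with the configuration (1S,2R,3R); the C2 methyl lies on the same face as the C1 chain and opposite to the C3 methyl, so the indolylmethyl group is cis to the C3 methyl. The fragile groups are the tetrasubstituted C6 alkene, which acid can move into the ring or trap as a lactone with the C1 acid chain, the free indole N–H with its electron-rich C2–C3 bond, and the carboxylic acid. The real difficulty is the quaternary C2, which sits between two tertiary stereocentres and is joined through a neopentyl methylene to the heteroaromatic ring, together with a tetrasubstituted alkene that has to be made next to the epimerisable C1. The plan exploits the fact that the C2 methyl carbon, C1 and C2 can be closed into a three-membered ring beside an oxygen function on C6. A C6 carbinol steers a methylene group to one face of a C1=C2 alkene, and the derived C6 ketone later directs cleavage of the C1–CH2 bond. That cleavage releases the methyl group on C2 and leaves C1 as a regiodefined enolate carbon; the C1 configuration is then set by alkylation of that enolate under control of the C2 and C3 substituents.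

## Logic of the disconnections

**Indole ring.** In 21 the C3–C3a and N1–C2 bonds of the pyrrole ring are cut, which leads through 20 and 19 to 17 and 18. The indole is the most oxidation- and acid-sensitive part, so it is made last from a masked aldehyde that is inert to everything before. This removes the heteroaromatic bicycle and leaves an achiral reagent. The forward step must use acid weak enough to spare the tetrasubstituted alkene and the neighbouring acid.

**Acid chain.** 17 is traced through 16 to 15 by lowering the oxidation level of the chain terminus. A terminal alkene is the sturdiest three-carbon precursor of the propanoic acid and comes from a reactive allyl electrophile. The forward steps must distinguish a monosubstituted from a tetrasubstituted alkene and oxidise without opening the acetal.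

**Isopropylidene.** The exocyclic C6=C bond of 15 is cut, through 14, back to 13 and a two-methyl acyl unit. The C6 carbonyl is the handle that every earlier step needs, and the alkene has two identical methyls, so no geometry has to be controlled. The forward step must form a C–C bond at a hindered, enolisable carbonyl without epimerising C1, and then lose CO2 cleanly.

**C1 chain and C2 methyl.** In 13 the C1–allyl bond is cut to give 12, and 12 is reconnected between C1 and the C2 methyl carbon to give 11. The three-membered ring hides the quaternary methyl and fixes the enolate regiochemistry. The forward step must break the external cyclopropane bond, alkylate faster than protons exchange, and choose the face of C1 anti to the C2 chain.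

**Cyclopropane (key disconnection).** 11 is taken back to 10, and both cyclopropane bonds of 10 (C1–CH2 and C2–CH2) are cut to give 9. The quaternary centre becomes a trisubstituted alkene carbon, and two stereocentres collapse into the single carbinol centre. The forward step must deliver the methylene syn to the hydroxyl.

**Carbinol.** The carbinol C–H bond of 9 is cut to give 8. Only one stereocentre has to be set, and it is remote from the existing one, so a chiral reagent is required.

**Side chain on the ring.** The bond between the ring β-carbon and the dioxolanylethyl chain of 8 is cut, through 7, to 4 and 5 (used as 6). Conjugate addition followed by re-oxidation places the chain on the β-carbon without touching the methyl stereocentre.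

**Ring.** The C=C bond of 4 and the bond between its methyl-bearing carbon and the adjacent CH2 are cut, through 3, to 1 and 2. This leaves two bulk chemicals and one catalytic enantioselective C–C bond formation. The forward step must cyclise without racemising the aldehyde α-centre.

## Other disconnections considered

Alternative 1: The ring is cut at C2–C3 and C1–C6, which leads back to the vinylallene (5E)-2-methylhepta-2,3,5-triene A1 and the enal ester methyl (4E)-5-formylhex-4-enoate A2.
- Forward key step: a Lewis acid promoted Diels–Alder reaction of A1 with A2 joins the allene central carbon to the β-carbon of the enal and the methyl-bearing diene terminus to its α-carbon. The product, methyl 3-[(1R,5R,6R)-6-formyl-5,6-dimethyl-2-(propan-2-ylidene)cyclohex-3-en-1-yl]propanoate A3, would carry the C6 isopropylidene, the quaternary C2 and both flanking stereocentres.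
- In its favour: the methyl-bearing terminus of A1 and the formyl-bearing carbon of A2 pair as the ortho rule predicts, and the E geometries of both partners map directly onto the C1/C2 and C2/C3 relationships. The chain arrives at the ester oxidation level and no ketone olefination is needed. On convergence and on step count to the carbocycle it is better than the chosen plan.
- Against it: A2 is a trisubstituted, α-branched dienophile, a class in which the formyl group often prefers the exo position, whereas A3 needs it endo (cis to the C3 methyl). One allene methyl of A1 points into the approaching dienophile. Absolute control would have to come from a chiral Lewis acid on an unusual pairing. A3 still needs selective saturation of the ring alkene of a conjugated diene and a two-carbon extension of a neopentyl aldehyde before the indole can be made.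
- Comparison: the chosen plan spreads the stereochemical load over three well-understood events. This alternative concentrates it in one cycloaddition whose endo/exo outcome is the open question; if that were secured, and once A1 and A2 are in hand, it would be the shorter route.

Alternative 2: C6–C1 and the bond between the first and second carbons of the acid chain are cut. This leads back to the dioxinone tert-butyl 3-[(2S,3R)-5-(2,2-dimethyl-4-oxo-4H-1,3-dioxin-6-yl)-2-ethenyl-2,3-dimethylpentyl]-1H-indole-1-carboxylate A4, in which the heterocycle is joined through C5, C4 and C3 to a C2 carrying methyl, vinyl and the N-Boc-indol-3-ylmethyl group.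
- Forward key step: irradiation of A4 would give the intramolecular [2+2] tricyclic photoadduct A5, closing the cyclohexane and a cyclobutane together. Opening of the dioxanone and retro-aldol cleavage of the cyclobutane would then give the keto acid A6.
- In its favour: the propanoic acid is delivered at the correct oxidation level in the same operation as the C1–C6 bond, which removes the hydroboration and oxidation steps of the chosen plan (better). The indole is in place early, so no acid-mediated indolisation is needed beside the sensitive alkene (also better).
- Against it: the quaternary C2 and tertiary C3 of A4 must be set in an open chain, which is harder than on a ring. The C1 configuration depends on how the tether folds in the excited state. The N-acylindole absorbs in the same region as the dioxinone and can enter its own photochemistry. A6 still needs the same ketone-to-isopropylidene conversion, now with an indole present.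
- Comparison: on the olefination problem the plans are equal, and on the chain the alternative is ahead. On the quaternary stereocentre and on predictability of the key step the chosen plan is ahead. The overall step count is unlikely to differ much once A4 is assembled.

Alternative 3: The ring is cut at C3–C4 and C1–C2, and a sacrificial ring A is added in thought between C6 and the chain on C1.
- Forward key step: a Diels–Alder reaction of the achiral diene 7-ethenyl-6,6-dimethyl-1,4-dioxaspiro[4.5]dec-7-ene A7 with the enal (2E)-2-{[1-(4-methylbenzenesulfonyl)-1H-indol-3-yl]methyl}but-2-enal A8, under a chiral cationic oxazaborolidine Lewis acid, would give the endo adduct A9. Later the formyl group becomes the C2 methyl. A retro-allylation across the bond between the former ketal carbon and the gem-dimethyl carbon then splits ring A, turning the gem-dimethyl carbon into the isopropylidene group and the oxygenated carbon into the chain terminus.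
- In its favour: all three stereocentres, with the indolylmethyl group already attached, come from one catalytic enantioselective step. This is better than the chosen plan, which uses two chiral catalysts and one substrate-controlled alkylation. Neither a ketone olefination nor a Fischer step is needed, and it is the most convergent plan.
- Against it: A8 is β-substituted and A7 is congested beside its internal diene carbon, so reactivity is a concern. The two alkyl substituents of A7 pull the orientation in opposite directions. The neopentyl aldehyde of A9 must be reduced to methyl in the presence of ketal and sulfonamide. The fragmentation must cleave the right C–C bond and protonate the allyl fragment at the ring carbon to place the alkene exocyclic, which is the least predictable operation, and a detosylation follows.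
- Comparison: in step count the two plans are probably equal once A7 and A8 are made. In mechanism the chosen plan is the more conservative; this one would be the more elegant if the fragmentation behaved.

Key step: step 5

Assumption: the sense of induction of the (S)-diphenylprolinol ether in step 1 and of the (S)-oxazaborolidine in step 4 is taken from the accepted enamine-shielding and oxazaborolidine–borane models; if either model failed on these substrates, the antipodal catalyst would be used.

## Route

Step 1
Reactants: 1 propanal; 2 but-3-en-2-one (methyl vinyl ketone)
Product: 4 (4R)-4-methylcyclohex-2-en-1-one, via (2R)-2-methyl-5-oxohexanal 3 (not isolated)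
Conditions: (S)-2-[methoxy(diphenyl)methyl]pyrrolidine (5 mol %), ethyl 3,4-dihydroxybenzoate (20 mol %), neat, 4 °C; then 0.1 M aq KOH, n-Bu4NOH (cat.), Et2O/THF, reflux
Reagents that add atoms: none
Why: Enamine-mediated Michael addition of the aldehyde to the enone, in which the bulky group of the (S)-pyrrolidine shields one face of the E-enamine so that the new centre of 3 should be R, followed by intramolecular aldol condensation of the methyl ketone onto the aldehyde. Mild biphasic base is chosen so that ring closure outpaces enolisation of the aldehyde stereocentre.

Step 2
Reactants: 4 (4R)-4-methylcyclohex-2-en-1-one; 5 2-(2-bromoethyl)-1,3-dioxolane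
Product: 7 trimethyl({(3S,4R)-3-[2-(1,3-dioxolan-2-yl)ethyl]-4-methylcyclohex-1-en-1-yl}oxy)silane, via Grignard reagent 6 (not isolated)
Conditions: Mg, THF, ≤25 °C (5 to 6); then CuBr·SMe2 (10 mol %), Me3SiCl, DMPU, 4, THF, −78 °C; Et3N, cold aq NaHCO3
Reagents that add atoms: chlorotrimethylsilane, C[Si](C)(C)Cl
Why: Copper-catalysed conjugate addition of a Grignard reagent accelerated by Me3SiCl, which traps the enolate as the C1=C2 silyl enol ether with fixed regiochemistry. Addition is expected anti to the C4 methyl (3S), but this centre is erased in step 3; reagent 6 is made and kept at or below 25 °C because it is thermally labile.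

Step 3
Reactants: 7 trimethyl({(3S,4R)-3-[2-(1,3-dioxolan-2-yl)ethyl]-4-methylcyclohex-1-en-1-yl}oxy)silane
Product: 8 (4R)-3-[2-(1,3-dioxolan-2-yl)ethyl]-4-methylcyclohex-2-en-1-one
Conditions: Pd(OAc)2 (1.1 equiv), MeCN, 23 °C
Reagents that add atoms: none
Why: Saegusa–Ito oxidation: the silyl enol ether gives a palladium enolate (divalent palladium on C2) and β-hydride elimination can only take the C3 hydrogen, which returns the enone with the chain on the β-carbon. The C4 stereocentre is untouched under these neutral conditions.

Step 4
Reactants: 8 (4R)-3-[2-(1,3-dioxolan-2-yl)ethyl]-4-methylcyclohex-2-en-1-one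
Product: 9 (1R,4R)-3-[2-(1,3-dioxolan-2-yl)ethyl]-4-methylcyclohex-2-en-1-ol
Conditions: (S)-2-methyl-CBS-oxazaborolidine (0.2 equiv), BH3·SMe2 (0.7 equiv), THF, −20 °C; MeOH
Reagents that add atoms: none
Why: Corey–Bakshi–Shibata reduction: the oxazaborolidine–borane complex binds the carbonyl with the alkenyl side as the larger group and delivers hydride intramolecularly, which should give the 1R carbinol. The C4 methyl is remote from the carbonyl and should exert little bias of its own, so the reagent decides and the hydroxyl ends trans to the C4 methyl.

Step 5
Reactants: 9 (1R,4R)-3-[2-(1,3-dioxolan-2-yl)ethyl]-4-methylcyclohex-2-en-1-ol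
Product: 10 (1S,2R,5R,6S)-6-[2-(1,3-dioxolan-2-yl)ethyl]-5-methylbicyclo[4.1.0]heptan-2-ol
Conditions: Et2Zn (5 equiv), CH2I2 (10 equiv), CH2Cl2, −10 → 23 °C; aq NH4Cl
Reagents that add atoms: diiodomethane, ICI
Why: Et2Zn first converts the hydroxyl of 9 into an ethylzinc alkoxide, and the iodomethylzinc carbenoid formed from Et2Zn and CH2I2 is held on that oxygen so that it lies over the neighbouring C=C bond. Methylene is then transferred in one concerted, suprafacial step through a butterfly-type transition state in which both new C–C bonds (to the chain-bearing carbon and to the vinylic CH) form as iodide leaves carbon for zinc. The closest known reaction type is the Et2Zn/CH2I2 (Furukawa) variant of the Simmons–Smith cyclopropanation of cyclohex-2-en-1-ols, which is reliably cis-directed. The three-membered ring closes by this [2+1] addition across one face of the alkene, so the ring fusion is necessarily cis. Both new stereocentres, C1 and C6 of the bicyclo[4.1.0]heptane, are controlled by the carbinol centre: delivery syn to oxygen should give 1S and 6S. The only selectivity needed is π-facial, since there is a single alkene and no regiochemical choice, and the substrate secures it twice, because the C5 methyl lies on the face opposite to the alkoxide and hinders the unwanted approach. The dioxolane is a spectator expected to tolerate ZnI2 at or below room temperature. An excess of carbenoid is planned because the alkene is trisubstituted and flanked by a branched carbon.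

Step 6
Reactants: 10 (1S,2R,5R,6S)-6-[2-(1,3-dioxolan-2-yl)ethyl]-5-methylbicyclo[4.1.0]heptan-2-ol
Product: 11 (1S,5R,6S)-6-[2-(1,3-dioxolan-2-yl)ethyl]-5-methylbicyclo[4.1.0]heptan-2-one
Conditions: (n-Pr4N)RuO4 (5 mol %), N-methylmorpholine N-oxide (1.5 equiv), 4 Å MS, CH2Cl2, 23 °C
Reagents that add atoms: none
Why: Ley–Griffith oxidation of a secondary cyclopropylcarbinol to the ketone under neutral conditions, which avoids cyclopropylcarbinyl cation chemistry and leaves the acetal intact.

Step 7
Reactants: 11 (1S,5R,6S)-6-[2-(1,3-dioxolan-2-yl)ethyl]-5-methylbicyclo[4.1.0]heptan-2-one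
Product: 13 (2S,3R,4R)-3-[2-(1,3-dioxolan-2-yl)ethyl]-3,4-dimethyl-2-(prop-2-en-1-yl)cyclohexan-1-one, via lithium enolate 12 (not isolated)
Conditions: Li (2.5 equiv), t-BuOH (1.0 equiv), NH3(l)/THF, −78 °C; isoprene; then CH2=CHCH2I (5 equiv), −78 → −33 °C; NH4Cl
Reagents that add atoms: 3-iodoprop-1-ene (allyl iodide), C=CCI
Why: Dissolving-metal cleavage of a conjugated cyclopropyl ketone followed by enolate alkylation: the ketyl breaks the external C1–C7 bond, which overlaps best with the carbonyl π system, so C7 becomes the methyl on the quaternary carbon and enolate 12 is formed only towards the former C1. Allyl iodide should then attack axially, anti to the axial dioxolanylethyl chain on the adjacent quaternary carbon in the half-chair that keeps the C4 methyl equatorial. The other half-chair would put the electrophile in a 1,3-diaxial clash with that methyl, so the 2S centre with allyl cis to the new methyl is expected.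

Step 8
Reactants: 13 (2S,3R,4R)-3-[2-(1,3-dioxolan-2-yl)ethyl]-3,4-dimethyl-2-(prop-2-en-1-yl)cyclohexan-1-one
Product: 14 (5S,6R,7R)-6-[2-(1,3-dioxolan-2-yl)ethyl]-3,3,6,7-tetramethyl-5-(prop-2-en-1-yl)-1-oxaspiro[3.5]nonan-2-one (either configuration at the spiro carbon C4)
Conditions: LiN(i-Pr)2 (1.15 equiv), S-phenyl 2-methylpropanethioate (1.1 equiv), THF, −78 °C; then 13, −78 → 0 °C; aq NH4Cl
Reagents that add atoms: S-phenyl 2-methylpropanethioate, CC(C)C(=O)Sc1ccccc1
Why: Aldol addition of a thioester lithium enolate to the ketone, with lactonisation of the aldolate and loss of thiolate on warming (β-lactone synthesis from thioester enolates and ketones). The spiro-carbon configuration is not controlled and need not be, since both epimers give the same alkene in step 9.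

Step 9
Reactants: 14 (5S,6R,7R)-6-[2-(1,3-dioxolan-2-yl)ethyl]-3,3,6,7-tetramethyl-5-(prop-2-en-1-yl)-1-oxaspiro[3.5]nonan-2-one
Product: 15 2-{2-[(1R,2S,6R)-1,6-dimethyl-3-(propan-2-ylidene)-2-(prop-2-en-1-yl)cyclohexyl]ethyl}-1,3-dioxolane
Conditions: toluene, silica gel (cat.), 100 °C
Reagents that add atoms: none
Why: Thermal [2+2] cycloreversion of a β-lactone with loss of CO2, a known route to tetrasubstituted alkenes; the new alkene carries two identical methyl groups, so no geometrical isomer can arise. The temperature is held near 100 °C to stay well below the onset of Cope rearrangement of the resulting 1,5-diene.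

Step 10
Reactants: 15 2-{2-[(1R,2S,6R)-1,6-dimethyl-3-(propan-2-ylidene)-2-(prop-2-en-1-yl)cyclohexyl]ethyl}-1,3-dioxolane
Product: 16 3-[(1S,2R,3R)-2-[2-(1,3-dioxolan-2-yl)ethyl]-2,3-dimethyl-6-(propan-2-ylidene)cyclohexyl]propan-1-ol
Conditions: 9-BBN (1.5 equiv), THF, 0 → 23 °C; then 3 M NaOH, 30% H2O2, 0 → 23 °C
Reagents that add atoms: hydrogen peroxide, OO
Why: Hydroboration–oxidation with a bulky dialkylborane: 9-BBN adds anti-Markovnikov to the monosubstituted alkene and should not react with the tetrasubstituted isopropylidene group; alkaline H2O2 then replaces boron by hydroxyl.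

Step 11
Reactants: 16 3-[(1S,2R,3R)-2-[2-(1,3-dioxolan-2-yl)ethyl]-2,3-dimethyl-6-(propan-2-ylidene)cyclohexyl]propan-1-ol
Product: 17 3-[(1S,2R,3R)-2-[2-(1,3-dioxolan-2-yl)ethyl]-2,3-dimethyl-6-(propan-2-ylidene)cyclohexyl]propanoic acid
Conditions: TEMPO (0.2 equiv), PhI(OAc)2 (2.2 equiv), MeCN/pH 7 phosphate buffer (1:1), 23 °C
Reagents that add atoms: water, O
Why: Nitroxyl-catalysed oxidation of a primary alcohol to the carboxylic acid through the aldehyde hydrate, with PhI(OAc)2 as terminal oxidant. Buffering near neutral pH is meant to keep the dioxolane closed and the electron-rich alkene untouched.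

Step 12
Reactants: 17 3-[(1S,2R,3R)-2-[2-(1,3-dioxolan-2-yl)ethyl]-2,3-dimethyl-6-(propan-2-ylidene)cyclohexyl]propanoic acid; 18 phenylhydrazine
Product: 21 suaveolindole (3-[(1S,2R,3R)-2-(1H-indol-3-ylmethyl)-2,3-dimethyl-6-(propan-2-ylidene)cyclohexyl]propanoic acid), via aldehyde 19 (not isolated), via phenylhydrazone 20 (not isolated)
Conditions: PhNHNH2 (1.2 equiv), AcOH/H2O (4:1), 50 °C; then 90 °C
Reagents that add atoms: none
Why: Fischer indole synthesis run directly on the acetal: aqueous acetic acid releases aldehyde 19, which condenses to hydrazone 20; ene-hydrazine formation, [3,3]-sigmatropic shift, rearomatisation, ring closure and loss of NH3 give the 3-substituted indole, the aldehyde α-carbon becoming indole C3. The free hydrazine is used without mineral acid so that the only acid present is a carboxylic acid, which should be too weak to protonate the tetrasubstituted alkene at a useful rate; no stereocentre is involved.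

## Compound list

1 | propanal | CCC=O | starting material
2 | but-3-en-2-one (methyl vinyl ketone) | CC(=O)C=C | starting material
3 | (2R)-2-methyl-5-oxohexanal | O=C[C@H](C)CCC(C)=O | intermediate
4 | (4R)-4-methylcyclohex-2-en-1-one | O=C1C=C[C@H](C)CC1 | intermediate
5 | 2-(2-bromoethyl)-1,3-dioxolane | BrCCC1OCCO1 | starting material
6 | [2-(1,3-dioxolan-2-yl)ethyl]magnesium bromide | Br[Mg]CCC1OCCO1 | intermediate
7 | trimethyl({(3S,4R)-3-[2-(1,3-dioxolan-2-yl)ethyl]-4-methylcyclohex-1-en-1-yl}oxy)silane | C[Si](C)(C)OC1=C[C@@H](CCC2OCCO2)[C@H](C)CC1 | intermediate
8 | (4R)-3-[2-(1,3-dioxolan-2-yl)ethyl]-4-methylcyclohex-2-en-1-one | O=C1C=C(CCC2OCCO2)[C@H](C)CC1 | intermediate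
9 | (1R,4R)-3-[2-(1,3-dioxolan-2-yl)ethyl]-4-methylcyclohex-2-en-1-ol | O[C@@H]1CC[C@@H](C)C(CCC2OCCO2)=C1 | intermediate
10 | (1S,2R,5R,6S)-6-[2-(1,3-dioxolan-2-yl)ethyl]-5-methylbicyclo[4.1.0]heptan-2-ol | O[C@@H]1CC[C@@H](C)[C@]2(CCC3OCCO3)C[C@H]12 | intermediate
11 | (1S,5R,6S)-6-[2-(1,3-dioxolan-2-yl)ethyl]-5-methylbicyclo[4.1.0]heptan-2-one | O=C1CC[C@@H](C)[C@]2(CCC3OCCO3)C[C@H]12 | intermediate
12 | lithium (3R,4R)-3-[2-(1,3-dioxolan-2-yl)ethyl]-3,4-dimethylcyclohex-1-en-1-olate | [Li+].[O-]C1=C[C@](C)(CCC2OCCO2)[C@H](C)CC1 | intermediate
13 | (2S,3R,4R)-3-[2-(1,3-dioxolan-2-yl)ethyl]-3,4-dimethyl-2-(prop-2-en-1-yl)cyclohexan-1-one | O=C1CC[C@@H](C)[C@@](C)(CCC2OCCO2)[C@@H]1CC=C | intermediate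
14 | (5S,6R,7R)-6-[2-(1,3-dioxolan-2-yl)ethyl]-3,3,6,7-tetramethyl-5-(prop-2-en-1-yl)-1-oxaspiro[3.5]nonan-2-one (spiro carbon undefined) | CC1(C)C(=O)OC12CC[C@@H](C)[C@@](C)(CCC3OCCO3)[C@@H]2CC=C | intermediate
15 | 2-{2-[(1R,2S,6R)-1,6-dimethyl-3-(propan-2-ylidene)-2-(prop-2-en-1-yl)cyclohexyl]ethyl}-1,3-dioxolane | CC(C)=C1CC[C@@H](C)[C@@](C)(CCC2OCCO2)[C@@H]1CC=C | intermediate
16 | 3-[(1S,2R,3R)-2-[2-(1,3-dioxolan-2-yl)ethyl]-2,3-dimethyl-6-(propan-2-ylidene)cyclohexyl]propan-1-ol | CC(C)=C1CC[C@@H](C)[C@@](C)(CCC2OCCO2)[C@@H]1CCCO | intermediate
17 | 3-[(1S,2R,3R)-2-[2-(1,3-dioxolan-2-yl)ethyl]-2,3-dimethyl-6-(propan-2-ylidene)cyclohexyl]propanoic acid | CC(C)=C1CC[C@@H](C)[C@@](C)(CCC2OCCO2)[C@@H]1CCC(=O)O | intermediate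
18 | phenylhydrazine | NNc1ccccc1 | starting material
19 | 3-[(1S,2R,3R)-2,3-dimethyl-2-(3-oxopropyl)-6-(propan-2-ylidene)cyclohexyl]propanoic acid | CC(C)=C1CC[C@@H](C)[C@@](C)(CCC=O)[C@@H]1CCC(=O)O | intermediate
20 | 3-[(1S,2R,3R)-2,3-dimethyl-2-[3-(2-phenylhydrazinylidene)propyl]-6-(propan-2-ylidene)cyclohexyl]propanoic acid | CC(C)=C1CC[C@@H](C)[C@@](C)(CCC=NNc2ccccc2)[C@@H]1CCC(=O)O | intermediate
21 | suaveolindole, 3-[(1S,2R,3R)-2-(1H-indol-3-ylmethyl)-2,3-dimethyl-6-(propan-2-ylidene)cyclohexyl]propanoic acid | CC(C)=C1CC[C@@H](C)[C@@](C)(Cc2c[nH]c3ccccc23)[C@@H]1CCC(=O)O | target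

## Step count and least certain steps

Total step count: 12. Longest linear sequence: 12 steps (from 1 and 2 to 21; 5 enters in step 2 and 18 in step 12).

**Step 5 (key step).** The most likely failure is incomplete methylene transfer, because the alkene is trisubstituted and sits beside a branched carbon. Prolonged exposure to excess carbenoid could then methylate the zinc alkoxide or let ZnI2 open the dioxolane. The fallback gives up hydroxyl direction. It sets out from 8 and adds dimethylsulfoxonium methylide (Me3S(O)I, NaH, DMSO) in a Corey–Chaykovsky conjugate cyclopropanation. Attack is expected anti to the C4 methyl, and the sequence comes back at 11, bypassing 9 and 10. This detour makes no compound outside the list (F0).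

**Step 7.** The likely failures are insufficient facial discrimination at C1, and proton exchange between enolate 12 and the product, which leads to allylation at the other α-carbon or to double allylation. The fallback sets out from 11. After the same Li/NH3 cleavage to 12 and removal of NH3, the enolate is acylated on oxygen with allyl chloroformate (TMEDA, THF, −78 °C) to give prop-2-en-1-yl (3R,4R)-3-[2-(1,3-dioxolan-2-yl)ethyl]-3,4-dimethylcyclohex-1-en-1-yl carbonate F1. A Tsuji–Trost decarboxylative allylation with zerovalent palladium (Pd(PPh3)4, or Pd2(dba)3 with a chiral diphosphine chosen to match the substrate bias) in THF then returns to 13. The enol carbonate locks the regiochemistry, the medium is neutral, and any C-acylated isomer would funnel to the same product.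

**Step 8 (with step 9).** The hindered, enolisable ketone may be deprotonated by the thioester enolate instead of adding it, or the aldolate may revert before it lactonises. The fallback sets out from 13 and uses a McMurry cross-coupling with excess acetone. Low-valent titanium is generated from TiCl3(DME)1.5 and Zn–Cu couple in DME at reflux. It comes back at 15, skipping 14. No compound outside the list is made (F0).

**Step 12.** At the temperature the sigmatropic shift needs, acid may move the tetrasubstituted alkene into the ring or let the C1 acid add to it as a lactone. The fallback sets out from 17. The acetal is hydrolysed separately under mild conditions (AcOH/THF/H2O 3:1:1, 45 °C) to aldehyde 19. The indole is then built under basic conditions by palladium-catalysed annulation with 2-iodoaniline (Pd(OAc)2, DABCO, DMF, 85 °C; enamine formation, oxidative addition, intramolecular Heck-type closure). It comes back at 21. Since 19 is already listed, no new compound arises (F0).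

**Step 4.** Reagent control may be incomplete, which would carry the cis-alcohol to the wrong cyclopropane face. The fallback sets out from 8. Luche reduction (NaBH4, CeCl3·7H2O, MeOH, −78 °C) should give 9 together with its epimer (1S,4R)-3-[2-(1,3-dioxolan-2-yl)ethyl]-4-methylcyclohex-2-en-1-ol F2. After separation, F2 is inverted by a Mitsunobu reaction with 4-nitrobenzoic acid (PPh3, diisopropyl azodicarboxylate) to (1R,4R)-3-[2-(1,3-dioxolan-2-yl)ethyl]-4-methylcyclohex-2-en-1-yl 4-nitrobenzoate F3. Methanolysis (K2CO3, MeOH) comes back at 9.

## Further compounds

F0 | step 5 | none | none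
F1 | step 7 | prop-2-en-1-yl (3R,4R)-3-[2-(1,3-dioxolan-2-yl)ethyl]-3,4-dimethylcyclohex-1-en-1-yl carbonate | C=CCOC(=O)OC1=C[C@](C)(CCC2OCCO2)[C@H](C)CC1
F0 | step 8 | none | none
F0 | step 12 | none | none
F2 | step 4 | (1S,4R)-3-[2-(1,3-dioxolan-2-yl)ethyl]-4-methylcyclohex-2-en-1-ol | O[C@H]1CC[C@@H](C)C(CCC2OCCO2)=C1
F3 | step 4 | (1R,4R)-3-[2-(1,3-dioxolan-2-yl)ethyl]-4-methylcyclohex-2-en-1-yl 4-nitrobenzoate | O=C(O[C@@H]1CC[C@@H](C)C(CCC2OCCO2)=C1)c1ccc(cc1)[N+](=O)[O-]
A1 | alternative 1 | (5E)-2-methylhepta-2,3,5-triene | C/C=C/C=C=C(C)C
A2 | alternative 1 | methyl (4E)-5-formylhex-4-enoate | COC(=O)CC/C=C(\C)C=O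
A3 | alternative 1 | methyl 3-[(1R,5R,6R)-6-formyl-5,6-dimethyl-2-(propan-2-ylidene)cyclohex-3-en-1-yl]propanoate | CC(C)=C1C=C[C@@H](C)[C@@](C)(C=O)[C@@H]1CCC(=O)OC
A4 | alternative 2 | tert-butyl 3-[(2S,3R)-5-(2,2-dimethyl-4-oxo-4H-1,3-dioxin-6-yl)-2-ethenyl-2,3-dimethylpentyl]-1H-indole-1-carboxylate | CC1(C)OC(=O)C=C(CC[C@@H](C)[C@@](C)(Cc2cn(C(=O)OC(C)(C)C)c3ccccc23)C=C)O1
A5 | alternative 2 | cis-anti-cis tricyclic photoadduct of A4 (cyclobutane fused to the cyclohexane and to the 2,2-dimethyl-1,3-dioxan-4-one; N-Boc-indol-3-ylmethyl on C2) | CC1(C)OC(=O)[C@@H]2C[C@H]3[C@](C)(Cc4cn(C(=O)OC(C)(C)C)c5ccccc45)[C@H](C)CC[C@]32O1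
A6 | alternative 2 | 3-[(1S,2R,3R)-2-{[1-(tert-butoxycarbonyl)-1H-indol-3-yl]methyl}-2,3-dimethyl-6-oxocyclohexyl]propanoic acid | O=C1CC[C@@H](C)[C@@](C)(Cc2cn(C(=O)OC(C)(C)C)c3ccccc23)[C@@H]1CCC(=O)O
A7 | alternative 3 | 7-ethenyl-6,6-dimethyl-1,4-dioxaspiro[4.5]dec-7-ene | C=CC1=CCCC2(OCCO2)C1(C)C
A8 | alternative 3 | (2E)-2-{[1-(4-methylbenzenesulfonyl)-1H-indol-3-yl]methyl}but-2-enal | C/C=C(\Cc1cn(S(=O)(=O)c2ccc(C)cc2)c2ccccc12)C=O
A9 | alternative 3 | endo Diels–Alder adduct of A7 and A8 (octalin ethylene ketal with formyl and N-tosylindol-3-ylmethyl groups on C2 and methyl on C3) | CC1(C)C2=CC[C@@H](C)[C@@](C=O)(Cc3cn(S(=O)(=O)c5ccc(C)cc5)c4ccccc34)[C@@H]2CCC12OCCO2
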